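**Retrosynthetic overview**
- The oxirane is the only ring made in the route, and it is made last. A catalyst-controlled epoxidation of the single trisubstituted alkene of a bromohydrin triene sets both epoxide carbons.
- The ring A alkene comes from a carvone-type enone by reductive 1,3-transposition (tosylhydrazone to allylic diazene). The central C=CH2 comes from chemoselective methylenation of a 1,4-diketone.
- Key disconnection: the bond between ring A C3 and the linker CH2 of that dissonant 1,4-diketone. It is formed by oxidative coupling of two ketone enolates, in which one donor α-carbon is turned into an acceptor.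
- The ring B methyl ketone comes from limonene-1,2-diol. A cyclic sulfate places Br with inversion to give the syn-bromohydrin, and the same pot cleaves the isopropenyl group to the acetyl group.
- Both carbocycles are bought intact: ring B from (1S,2S,4R)-limonene-1,2-diol and ring A from (S)-carvone.

Assumption: (1S,2S,4R)-(+)-limonene-1,2-diol and (S)-(+)-carvone are bought as single enantiomers. p-Menthane numbering is used in the explanations (ring A: C1 = CMe, C3 = carbon bearing the linker, C4 = carbon bearing isopropenyl; ring B the same with primes).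

**Step 1**
Reactants: 1 (1S,2S,4R)-limonene-1,2-diol
Product: 3 (1S,2S,4R)-4-acetyl-1-methylcyclohexane-1,2-diyl cyclic sulfate (trans-fused 1,3,2-dioxathiolane 2,2-dioxide), via cyclic sulfite 2 (not isolated)
Conditions: SOCl2 (1.2 equiv), Et3N (2.5 equiv), CH2Cl2, 0 °C; salts filtered off, crude carried on; RuCl3·xH2O (1 mol %), NaIO4 (3.5 equiv), MeCN/CH2Cl2/H2O, 0 °C to rt
Reagents that add atoms: thionyl chloride O=S(Cl)Cl; sodium periodate [Na+].[O-]I(=O)(=O)=O
Why: In this Sharpless cyclic sulfite/sulfate sequence the catalytic RuO4 oxidises S=O to SO2 and also cleaves the only alkene (C=CH2 to C=O), no C–O bond is broken so C1', C2' and C4' keep their configuration, and the near-neutral medium does not enolise the new ketone.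

**Step 2**
Reactants: 3 (1S,2S,4R)-4-acetyl-1-methylcyclohexane-1,2-diyl cyclic sulfate
Product: 5 1-[(1R,3R,4S)-3-bromo-4-hydroxy-4-methylcyclohexyl]ethan-1-one (syn-bromohydrin ketone), via lithium sulfate monoester 4 (not isolated)
Conditions: LiBr (3 equiv), DMF, 60 °C; then H2SO4 (cat.), H2O (2 equiv), THF, rt
Reagents that add atoms: lithium bromide [Li+].[Br-]
Why: In this SN2 opening of a 1,2-cyclic sulfate, bromide attacks the secondary C2' with inversion while the tertiary C1'–O bond is tied up as sulfate and cannot close an epoxide, so S–O hydrolysis of the monoester gives the cis bromohydrin (Br, CH3 and acetyl equatorial, OH axial), which is also the thermodynamic epimer at C4'.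

**Step 3**
Reactants: 5 1-[(1R,3R,4S)-3-bromo-4-hydroxy-4-methylcyclohexyl]ethan-1-one; 6 (S)-(+)-carvone, (5S)-2-methyl-5-(prop-1-en-2-yl)cyclohex-2-en-1-one
Product: 9 (5S,6R)-6-{2-[(1R,3R,4S)-3-bromo-4-hydroxy-4-methylcyclohexyl]-2-oxoethyl}-2-methyl-5-(prop-1-en-2-yl)cyclohex-2-en-1-one, via dilithium alkoxide-enolate 7 (not isolated), via lithium dienolate 8 (not isolated)
Conditions: 5 (1 equiv) + 6 (3 equiv) added to LiN(i-Pr)2 (5.2 equiv), THF, −78 °C, 45 min; CuCl2 (4.2 equiv) in DMF, −78 °C, 1 h; H2O quench at −78 °C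
Reagents that add atoms: none
Why: In this oxidative enolate heterocoupling (Saegusa type), divalent copper removes one electron from the cross-conjugated carvone enolate to give an electrophilic α-keto radical (an enolonium equivalent at the one-electron level), the unhindered CH2 terminus of the kinetic methyl-ketone enolate captures it so that two natural donor carbons are joined as a 1,4-diketone, and the bond forms anti to the neighbouring isopropenyl group to give the trans C3/C4 pair, which is also the equilibrium epimer.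

**Step 4**
Reactants: 9 the 1,4-diketone
Product: 10 (5S,6R)-6-{2-[(1R,3R,4S)-3-bromo-4-hydroxy-4-methylcyclohexyl]prop-2-en-1-yl}-2-methyl-5-(prop-1-en-2-yl)cyclohex-2-en-1-one
Conditions: Ph3PCH3Br (1.5 equiv), KOt-Bu (1.4 equiv), THF, 0 °C; then 9, −78 to 0 °C
Reagents that add atoms: methyltriphenylphosphonium bromide C[P+](c1ccccc1)(c1ccccc1)c1ccccc1.[Br-]
Why: This Wittig methylenation is selective on steric and electronic grounds, because the ring carbonyl is conjugated and flanked by the methyl-bearing sp2 carbon and the newly branched C3 so only the side-chain ketone reacts, the slight excess of phosphonium salt leaves no free alkoxide base, and the equatorial bromide has no antiperiplanar hydrogen for E2.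

**Step 5**
Reactants: 10 the methylenated enone
Product: 11 p-toluenesulfonylhydrazone of 10 (C2=N–NHTs)
Conditions: TsNHNH2 (1.5 equiv), pyridinium p-toluenesulfonate (10 mol %), EtOH, 60 °C
Reagents that add atoms: p-toluenesulfonyl hydrazide Cc1ccc(cc1)S(=O)(=O)NN
Why: This acid-catalysed hydrazone condensation occurs at the only carbonyl left, and the mild acid does not touch the tertiary alcohol, the bromide or the 1,1-disubstituted alkenes and creates no stereocenter.

**Step 6**
Reactants: 11 the tosylhydrazone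
Product: 14 (1S,2R,4R)-2-bromo-1-methyl-4-{3-[(1S,6S)-3-methyl-6-(prop-1-en-2-yl)cyclohex-2-en-1-yl]prop-1-en-2-yl}cyclohexan-1-ol, via N-boryl tosylhydrazine 12 (not isolated), via allylic diazene 13 (not isolated)
Conditions: catecholborane (3 equiv), CHCl3, −10 °C to rt; then NaOAc·3H2O (5 equiv), reflux
Reagents that add atoms: none
Why: In this Kabalka–Hutchins reductive transposition, hydride adds to C=N, acetate triggers loss of sulfinate, and the allylic diazene loses N2 by a retro-ene shift that puts H on C6 and moves the alkene regiospecifically to C1=C2, while C3 and C4 stay untouched and uncatalysed catecholborane does not hydroborate the alkenes at this temperature.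

**Step 7**
Reactants: 14 the bromohydrin triene
Product: 15 (1S,2R,4R)-2-bromo-1-methyl-4-{3-[(1R,2R,3S,6S)-6-methyl-3-(prop-1-en-2-yl)-7-oxabicyclo[4.1.0]heptan-2-yl]prop-1-en-2-yl}cyclohexan-1-ol (CNP0213097.1)
Conditions: 1,2:4,5-di-O-isopropylidene-β-D-erythro-2,3-hexodiulo-2,6-pyranose (D-fructose-derived Shi ketone, 30 mol %), Oxone (2KHSO5·KHSO4·K2SO4, 1.2 equiv KHSO5), K2CO3, Bu4NHSO4 (4 mol %), MeCN/CH2(OMe)2/aq Na2B4O7 buffer (pH 10.5), 0 °C
Reagents that add atoms: potassium peroxymonosulfate [K+].[O-]S(=O)(=O)OO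
Why: In this Shi asymmetric epoxidation the chiral dioxirane reacts through the spiro transition state with the only trisubstituted alkene (1,1-disubstituted alkenes are poor substrates) and attacks the same face as in the (R,R)-selective epoxidation of 1-substituted cyclohexenes, which here is the face anti to isopropenyl and syn to the C3 side chain and gives (1S,2R) in p-menthane numbering, while the cis-bromohydrin cannot close to an epoxide at this pH.

**Compound list**
1 | (1S,2S,4R)-1-methyl-4-(prop-1-en-2-yl)cyclohexane-1,2-diol, (+)-limonene-1,2-diol (trans-diaxial OH groups, isopropenyl equatorial) | CC(=C)[C@@H]1CC[C@](C)(O)[C@@H](O)C1 | starting material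
2 | (1S,2S,4R)-p-menth-8-ene-1,2-diyl cyclic sulfite (trans-fused, mixture at sulfur) | CC(=C)[C@@H]1CC[C@]2(C)OS(=O)O[C@H]2C1 | intermediate
3 | (1S,2S,4R)-4-acetyl-1-methylcyclohexane-1,2-diyl cyclic sulfate (trans-fused) | CC(=O)[C@@H]1CC[C@]2(C)OS(=O)(=O)O[C@H]2C1 | intermediate
4 | lithium (1S,2R,4R)-4-acetyl-2-bromo-1-methylcyclohexyl sulfate | CC(=O)[C@@H]1CC[C@](C)(OS(=O)(=O)[O-])[C@H](Br)C1.[Li+] | intermediate
5 | 1-[(1R,3R,4S)-3-bromo-4-hydroxy-4-methylcyclohexyl]ethan-1-one (Br and OH cis) | CC(=O)[C@@H]1CC[C@](C)(O)[C@H](Br)C1 | intermediate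
6 | (S)-(+)-carvone, (5S)-2-methyl-5-(prop-1-en-2-yl)cyclohex-2-en-1-one | CC1=CC[C@@H](CC1=O)C(=C)C | starting material
7 | dilithium alkoxide and kinetic (CH2) enolate of 5 | [Li+].[Li+].C=C([O-])[C@@H]1CC[C@](C)([O-])[C@H](Br)C1 | intermediate
8 | lithium cross-conjugated (α') dienolate of 6 | [Li+].CC1=CC[C@@H](C=C1[O-])C(=C)C | intermediate
9 | (5S,6R)-6-{2-[(1R,3R,4S)-3-bromo-4-hydroxy-4-methylcyclohexyl]-2-oxoethyl}-2-methyl-5-(prop-1-en-2-yl)cyclohex-2-en-1-one (side chain trans to isopropenyl) | O=C(C[C@@H]1[C@@H](C(=C)C)CC=C(C)C1=O)[C@@H]1CC[C@](C)(O)[C@H](Br)C1 | intermediate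
10 | (5S,6R)-6-{2-[(1R,3R,4S)-3-bromo-4-hydroxy-4-methylcyclohexyl]prop-2-en-1-yl}-2-methyl-5-(prop-1-en-2-yl)cyclohex-2-en-1-one | C=C(C[C@@H]1[C@@H](C(=C)C)CC=C(C)C1=O)[C@@H]1CC[C@](C)(O)[C@H](Br)C1 | intermediate
11 | p-toluenesulfonylhydrazone of 10 | C=C(C[C@@H]1[C@@H](C(=C)C)CC=C(C)C1=NNS(=O)(=O)c2ccc(C)cc2)[C@@H]3CC[C@](C)(O)[C@H](Br)C3 | intermediate
12 | N-(1,3,2-benzodioxaborol-2-yl)-N'-tosylhydrazine from hydride addition to 11 (new C2 centre transient, not specified) | C=C(C[C@@H]1[C@@H](C(=C)C)CC=C(C)C1N(B2Oc3ccccc3O2)NS(=O)(=O)c2ccc(C)cc2)[C@@H]1CC[C@](C)(O)[C@H](Br)C1 | intermediate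
13 | allylic diazene (C2–N=NH) from 12 | C=C(C[C@@H]1[C@@H](C(=C)C)CC=C(C)C1N=N)[C@@H]1CC[C@](C)(O)[C@H](Br)C1 | intermediate
14 | (1S,2R,4R)-2-bromo-1-methyl-4-{3-[(1S,6S)-3-methyl-6-(prop-1-en-2-yl)cyclohex-2-en-1-yl]prop-1-en-2-yl}cyclohexan-1-ol | C=C(C[C@@H]1[C@@H](C(=C)C)CCC(C)=C1)[C@@H]1CC[C@](C)(O)[C@H](Br)C1 | intermediate
15 | (1S,2R,4R)-2-bromo-1-methyl-4-{3-[(1R,2R,3S,6S)-6-methyl-3-(prop-1-en-2-yl)-7-oxabicyclo[4.1.0]heptan-2-yl]prop-1-en-2-yl}cyclohexan-1-ol | C=C(C[C@@H]1[C@@H](C(=C)C)CC[C@]2(C)O[C@H]12)[C@@H]1CC[C@](C)(O)[C@H](Br)C1 | target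

**Step count**
Total step count: 7. Longest linear sequence: 7 (1 to 15). Compound 6 enters unmodified in step 3.

**The three steps most likely to fail**

1) The oxidative coupling (step 3) is the riskiest step.
- Risks: carvone homodimer, proton transfer between the enolates, and cyclopropane formation if the enolate of 5 equilibrates to C4' (1,3-displacement of bromide).
- The fallback sets out from 5 and 6 and comes back at 9. It replaces the one-electron coupling by a discrete two-electron enolonium species.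
- 5 with LiN(i-Pr)2 (2.2 equiv)/Me3SiCl gives the bis-silylated kinetic enol ether F1. 6 with LiN(i-Pr)2/Me3SiCl gives the cross-conjugated silyl dienol ether F2.
- F1 is treated with PhI(OAc)2 and BF3·OEt2 in CH2Cl2 at −78 °C to give the O-bound trivalent-iodine enolonium species F3.
- F2 attacks the CH2 carbon of F3 anti to its isopropenyl group, with loss of iodobenzene, to give the O-silylated diketone F4.
- Dilute HCl in THF removes the tertiary silyl ether and gives 9.

2) The epoxidation (step 7) fights the substrate bias.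
- Risk: peracids and halohydrin routes both prefer the face anti to the C3 side chain, so the catalyst may give a poor diastereomer ratio.
- The fallback sets out from 14 and comes back at 15. It gives up face control and separates the diastereomers chemically.
- m-CPBA (1.0 equiv), NaHCO3, CH2Cl2, −20 °C epoxidises only the trisubstituted alkene. It gives 15 together with the epoxide diastereomer F5.
- Heating the mixture with pyrrolidine/H2O opens only F5, because its secondary C2 can be attacked in the trans-diaxial sense. This gives the amino alcohol F6.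
- 15 would need attack at the tertiary C1, so it survives and is isolated by chromatography.

3) The bromide opening (step 2) is hindered.
- Risks: the incoming bromide becomes axial and 1,3-syn to the axial acetyl group of the trans-fused sulfate, and the tertiary C–O bond may ionise instead.
- The fallback sets out from 1 and comes back at 5. It displaces an axial leaving group on the unconstrained chair.
- MsCl/pyridine at 0 °C gives the secondary mesylate F7.
- Me3SiOTf/2,6-lutidine at −78 °C masks the tertiary hydroxyl, so that it cannot close the epoxide, and gives the silyl ether mesylate F8.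
- LiBr in DMF at 70 °C inverts C2' to the equatorial bromide F9.
- O3 in CH2Cl2 at −78 °C, then Me2S, cleaves the isopropenyl group to the silyl-protected ketone F10.
- Dilute HCl in THF then gives 5.

**Further compounds**
F1 | step 3 | {[(1S,2R,4R)-2-bromo-1-methyl-4-(1-trimethylsilyloxyethenyl)cyclohexyl]oxy}trimethylsilane | C=C(O[Si](C)(C)C)[C@@H]1CC[C@](C)(O[Si](C)(C)C)[C@H](Br)C1
F2 | step 3 | trimethyl{[(3S)-6-methyl-3-(prop-1-en-2-yl)cyclohexa-1,5-dien-1-yl]oxy}silane | CC1=CC[C@@H](C=C1O[Si](C)(C)C)C(=C)C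
F3 | step 3 | acetoxy(phenyl)-λ3-iodanyl enolate (enolonium species) of the O-trimethylsilyl ether of 5 | C=C(OI(OC(C)=O)c1ccccc1)[C@@H]1CC[C@](C)(O[Si](C)(C)C)[C@H](Br)C1
F4 | step 3 | tertiary O-trimethylsilyl ether of 9 | O=C(C[C@@H]1[C@@H](C(=C)C)CC=C(C)C1=O)[C@@H]1CC[C@](C)(O[Si](C)(C)C)[C@H](Br)C1
F5 | step 7 | (1S,2R,4R)-2-bromo-1-methyl-4-{3-[(1S,2R,3S,6R)-6-methyl-3-(prop-1-en-2-yl)-7-oxabicyclo[4.1.0]heptan-2-yl]prop-1-en-2-yl}cyclohexan-1-ol (oxirane on the isopropenyl face) | C=C(C[C@@H]1[C@@H](C(=C)C)CC[C@@]2(C)O[C@@H]12)[C@@H]1CC[C@](C)(O)[C@H](Br)C1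
F6 | step 7 | trans-diaxial amino alcohol from F5 (ring A C1–OH on the isopropenyl face, C2–pyrrolidin-1-yl on the opposite face) | C=C(C[C@@H]1[C@@H](C(=C)C)CC[C@@](C)(O)[C@@H]1N2CCCC2)[C@@H]3CC[C@](C)(O)[C@H](Br)C3
F7 | step 2 | (1S,2S,4R)-1-hydroxy-p-menth-8-en-2-yl methanesulfonate | CC(=C)[C@@H]1CC[C@](C)(O)[C@@H](OS(C)(=O)=O)C1
F8 | step 2 | (1S,2S,4R)-1-(trimethylsilyloxy)-p-menth-8-en-2-yl methanesulfonate | CC(=C)[C@@H]1CC[C@](C)(O[Si](C)(C)C)[C@@H](OS(C)(=O)=O)C1
F9 | step 2 | {[(1S,2R,4R)-2-bromo-1-methyl-4-(prop-1-en-2-yl)cyclohexyl]oxy}trimethylsilane | CC(=C)[C@@H]1CC[C@](C)(O[Si](C)(C)C)[C@H](Br)C1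
F10 | step 2 | 1-[(1R,3R,4S)-3-bromo-4-methyl-4-(trimethylsilyloxy)cyclohexyl]ethan-1-one | CC(=O)[C@@H]1CC[C@](C)(O[Si](C)(C)C)[C@H](Br)C1
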